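In a one-step world a substrate falls by a single first-order law, so the logarithm of its charge over what is left counts the turnovers offered to each molecule, and that is the count I kept for the left-handed substrate.

| flask | left-handed substrate | right-handed substrate | reagent | precatalyst | remark | time |
|---|---|---|---|---|---|---|
| grey | 20 mM | 20 mM | 60 mM | 1 mM | run made earlier |  |
| amber | 20 mM | 20 mM | 60 mM | 4 mM | run made earlier |  |
| flask | 20 mM | 20 mM | 60.0 mM | 2.0 mM |  | 10 d |

- grey (time / d: left-handed substrate / %, right-handed substrate / %): 0.333: 48, 50; 0.833: 45, 50; 1.67: 47, 49; 2.50: 44, 49; 4.00: 40, 45; 5.00: 37, 45; 6.00: 33, 45
- amber (time / d: left-handed substrate / %, right-handed substrate / %): 0.833: 46, 49; 1.67: 40, 46; 2.50: 35, 47; 3.00: 34, 45; 4.00: 28, 42; 5.00: 29, 39; 6.00: 22, 39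

(standard deviation of a reading: 1.5 percentage points)

* part of the left-handed substrate and right-handed substrate charged together that has reacted at 10 d
* excess of left-handed product over right-handed product in the product at 10 d
* excess of right-handed substrate over left-handed substrate among what is left of the two at 10 d

- free catalyst is single-handed; left-handed substrate and right-handed substrate are mirror images of each other, charged as a racemate, each of them at the stated concentration
- the numbers in the tables scatter by 1.5 percentage points (one standard deviation)
- on the list of suspects stand: reagent + free catalyst + left-handed substrate -> free catalyst + left-handed product; 2 free catalyst -> spent catalyst; precatalyst -> free catalyst; reagent + free catalyst + right-handed substrate -> free catalyst + right-handed product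
- an excess is the difference of the two amounts in percent of their sum
- an excess is below zero if the other one leads

At 6.00 d the grey run had offered 0.416 turnovers and the amber run 0.821, so raising the precatalyst from 1 mM to 4 mM multiplied the count by 1.98, which I call the charge gain. The flask's 2.0 mM is the geometric middle of the two charges, so I multiplied the grey count by the square root of that gain and got 0.584 at the same time. The same middle at 4.00 d was 0.360, and since the readings stop at 6.00 d, I assumed that the remaining 4.00 d ran at half that late pace, which gave 0.808 turnovers. The amber readings gave a selectivity factor, the left-handed count over the right-handed count, of 3.30, so my own reckoning came to 38.6% reacted, a product excess of 43.7% and a substrate excess of 27.4%.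

The forecast, reasoning that “Four times the precatalyst only doubles the rate”, stood close by at 37%, 45% and 27% for the same three answers.

The flask gave 35.1% reacted, a product excess of 41.7% and a substrate excess of 22.5%.

    reagent + free catalyst + left-handed substrate → free catalyst + left-handed product (k = 0.0300 L² mol⁻² s⁻¹)
    2 free catalyst → spent catalyst (k = 0.00340 L mol⁻¹ s⁻¹)
    precatalyst → free catalyst (k = 5.10 × 10⁻⁶ s⁻¹)
    reagent + free catalyst + right-handed substrate → free catalyst + right-handed product (k = 0.0100 L² mol⁻² s⁻¹)

At the end the flask kept 50% of its charged left-handed substrate and 80% of its right-handed substrate, which is 0.686 turnovers offered, fewer than my 0.808, with a selectivity factor of 3.00. The neighbouring flask charged with 8.0 mM of precatalyst took the same multiple of charge as amber took of grey, so the charge gain made its count 1.36, which meant 12.8% left-handed substrate, 31.8% right-handed substrate and 55.4% reacted. That neighbour ended with 14.3% left-handed substrate, 32.9% right-handed substrate and 52.8% reacted.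

(Readings and results were computed from invented constants, noise included.)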